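The theta run, which is this very flask followed so far, shows the target falling after its peak, from 33.5% at 5.00 h to 25.7% at 8.00 h, and we must decide what to do at 10 h.

| flask | starting material | remark | time |
|---|---|---|---|
| theta | 1 M | the very flask that is asked about, followed so far |  |
| zeta | 0.67 M | run made earlier |  |
| flask | 1.0 M |  | 10 h |

theta run (percent of the starting material charged)

| time / h | target / % | starting material / % |
|---|---|---|
| 0.667 | 14.1 | 58.9 |
| 1.00 | 21.9 | 45.0 |
| 1.33 | 28.1 | 37.2 |
| 2.50 | 38.6 | 16.6 |
| 3.00 | 37.6 | 9.3 |
| 5.00 | 33.5 | 2.1 |
| 8.00 | 25.7 | 0.9 |

zeta run (percent of the starting material charged)

| time / min | target / % | starting material / % |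
|---|---|---|
| 4.00 | 0 | 94.6 |
| 6.00 | 2.3 | 93.0 |
| 8.00 | 0.8 | 90.7 |
| 15.0 | 3.7 | 82.8 |
| 20.0 | 8.0 | 76.7 |
| 30.0 | 11.2 | 67.9 |
| 50.0 | 18.8 | 52.8 |

(each reading ± 1 percentage point)

- north-east: at 10 h add starting material, 50.0% of the amount charged, then wait 20 h
- south-east: change nothing and wait 20 h more
- west: at 10 h take out 90% of the target then present, then wait 20 h

- what is taken out of target is counted as made
- additions bring no volume worth counting

1. target, in percent of the starting material first charged, at 10 h
2. what to do for the largest gain in target; "none" if nothing gains more than 2 percentage points (north-east / south-east / west / none)
3. target present, with what was taken out counted in, in percent of the starting material first charged, after north-east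
4. target present, with what was taken out counted in, in percent of the starting material first charged, after west

We work in logarithms, because the decision hangs on how many powers of ten the target loses. We call the decade time the hours the target takes to lose one power of ten, and these two readings give 26.1 h, with their scatter in it. So our own reckoning puts the target at 21.5% at 10 h, and the further 20 h costs 0.766 of a decade.

West is the option to test. It gains 2 percentage points only if the flask holds 4.15% of target at the end, but the decade time leaves 0.368%, which is less. That would say stop and work up. But at 8.00 h, 73.4% of the charge stands in neither column of the theta run, and our 0.368% counts none of it as coming back.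

The forecast gives 22% now, 9% after north-east and 20.2% after west, and its choice is none. Its ground is that it will “treat the decay as irreversible”.

The flask gives 19.7% at 10 h, 17.4% after north-east and 26.6% after west, so the best choice is west, a gain of 6.9 points.

    2 starting material → self-condensation product (k = 1.37 × 10⁻⁵ M⁻¹ s⁻¹)
    starting material → intermediate (k = 1.98 × 10⁻⁴ s⁻¹)
    intermediate ⇌ target (K = 2.93, k = 6.82 × 10⁻⁴ s⁻¹)
    intermediate ⇌ isomer of the product (K = 21.0, k = 2.29 × 10⁻⁴ s⁻¹)

After west the flask holds 8.87% of target at the end, more than the 4.15% required, where the decade time promised 0.368%. Part of the reason lies in two steps that act together, the backward run from target to intermediate and the conversion of intermediate into isomer of the product: at 10 h the flask holds 19.7% of target, the run without the backward step 75.0%, and the run without that conversion 69.8%. For the neighbour flask read at 15 h, the decade time carried on from 19.7% gives 12.7%, and the computed result is 14.1%.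

The runs are calculated with constants of no real substance, and the scatter is random.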